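## Retrosynthetic overview

- The target comes from global desilylation of a bis-TIPS epoxy-butenolide. The butenolide is closed last, by O-acetoxyacetylation and intramolecular aldol condensation of a tertiary α-hydroxy aryl ketone.
- The epoxide is set by Shi epoxidation of the prenyl group while it is the only C=C in the molecule.
- The quaternary carbinol (C–C bond between the two halves, R configuration) comes from an enantioselective reductive Chan rearrangement (1,2-acyl shift from O to C) of an α-aroyloxy acrylate. This is the key step.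
- The α-aroyloxy acrylate comes from a Heck coupling of a prenylated aryl iodide with methyl 2-(aroyloxy)acrylate.
- Fragments: 4-iodophenol + prenyl bromide; 4-bromophenol + CO2 + methyl pyruvate. Ring order: epoxide (step 8), then butenolide (step 9).

The ligand enantiomer in step 7 is not assigned in advance; which antipode of DTBM-SEGPHOS gives the (R)-carbinol must be fixed by a first experiment. TIPSO = (triisopropylsilyl)oxy.

## Route

Step 1
Reactants: 1 4-bromophenol
Product: 2 (4-bromophenoxy)triisopropylsilane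
Conditions: TIPSCl, imidazole, DMF, rt
Reagents that add atoms: chloro(triisopropyl)silane, CC(C)[Si](Cl)(C(C)C)C(C)C
Why: Imidazole-mediated O-silylation; the aryl TIPS ether survives BuLi, Pd, CuH, pH 10.5 and DBU and is removed by fluoride at the end.

Step 2
Reactants: 2 (4-bromophenoxy)triisopropylsilane; 3 carbon dioxide
Product: 6 4-[(triisopropylsilyl)oxy]benzoic acid, via aryllithium 4 (not isolated), via lithium carboxylate 5 (not isolated)
Conditions: n-BuLi, THF, −78 °C; CO2 (g), −78 °C → rt; cold 1 M HCl work-up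
Reagents that add atoms: none
Why: Bromine–lithium exchange followed by carboxylation of the aryllithium with CO2.

Step 3
Reactants: 6 4-[(triisopropylsilyl)oxy]benzoic acid; 7 methyl pyruvate
Product: 9 methyl 2-({4-[(triisopropylsilyl)oxy]benzoyl}oxy)prop-2-enoate, via acid chloride 8 (not isolated)
Conditions: (COCl)2, DMF (cat.), CH2Cl2, 0 °C → rt, evaporate; then 7, Et3N, DMAP (cat.), CH2Cl2, 0 °C → rt
Reagents that add atoms: none
Why: Acid chloride formation, then O-acylation of the amine-generated enolate of methyl pyruvate (enol ester formation).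

Step 4
Reactants: 10 4-iodophenol; 11 1-bromo-3-methylbut-2-ene (prenyl bromide)
Product: 13 4-iodo-2-(3-methylbut-2-en-1-yl)phenol, via sodium phenolate 12 (not isolated)
Conditions: NaH (1.0 equiv), toluene, 0 °C → rt
Reagents that add atoms: none
Why: ortho-C-alkylation of a sodium phenolate in a non-polar solvent (tight ion pair steers SN2 to the ortho carbon; para is blocked by iodine).

Step 5
Reactants: 13 4-iodo-2-(3-methylbut-2-en-1-yl)phenol
Product: 14 [4-iodo-2-(3-methylbut-2-en-1-yl)phenoxy]triisopropylsilane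
Conditions: TIPSCl, imidazole, DMAP (cat.), DMF, 40 °C
Reagents that add atoms: chloro(triisopropyl)silane, CC(C)[Si](Cl)(C(C)C)C(C)C
Why: O-silylation of the hindered phenol; it masks the phenol that would otherwise quench enolates and later attack the epoxide.

Step 6
Reactants: 14 [4-iodo-2-(3-methylbut-2-en-1-yl)phenoxy]triisopropylsilane; 9 methyl 2-({4-[(triisopropylsilyl)oxy]benzoyl}oxy)prop-2-enoate
Product: 15 methyl (2Z)-3-{3-(3-methylbut-2-en-1-yl)-4-[(triisopropylsilyl)oxy]phenyl}-2-({4-[(triisopropylsilyl)oxy]benzoyl}oxy)prop-2-enoate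
Conditions: Pd(OAc)2 (5 mol %), n-Bu4NCl, NaHCO3, DMF, 70 °C
Reagents that add atoms: none
Why: Mizoroki–Heck arylation (Jeffery conditions) at the unsubstituted alkene terminus, as for 2-acylamino acrylates; syn β-hydride elimination puts the aryl trans to the ester (Z), and the trisubstituted prenyl alkene does not react.

Step 7
Reactants: 15 methyl (2Z)-3-{3-(3-methylbut-2-en-1-yl)-4-[(triisopropylsilyl)oxy]phenyl}-2-({4-[(triisopropylsilyl)oxy]benzoyl}oxy)prop-2-enoate
Product: 17 methyl (2R)-2-hydroxy-2-({3-(3-methylbut-2-en-1-yl)-4-[(triisopropylsilyl)oxy]phenyl}methyl)-3-oxo-3-{4-[(triisopropylsilyl)oxy]phenyl}propanoate, via silyl ether 16 (not isolated)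
Conditions: Cu(OAc)2 (5 mol %), DTBM-SEGPHOS (5.5 mol %, its enantiomer chosen for the (R)-carbinol), (EtO)2MeSiH (1.2 equiv), THF, −20 °C → rt; then 1 M aq. HCl, THF, 0 °C
Reagents that add atoms: none
Why: Proposed new method: asymmetric reductive Chan rearrangement. Ligated CuH delivers hydride to the β-carbon of the α-aroyloxy acrylate; the resulting α-aroyloxy copper enolate, held in the chiral bisphosphine pocket, attacks its own aroyl C=O from one enolate face (3-exo addition to an oxiranolate that collapses with C–O cleavage, an anionic 1,2-acyl shift from O to C). This forms the C2–C3 bond and the (R)-quaternary carbinol, and the copper alkoxide is then silylated by the silane to regenerate CuH. The closest known reactions are the base-induced Chan rearrangement of α-acyloxy esters (lithium enolates, racemic) and CuH-catalysed enantioselective reductive aldol and reductive Dieckmann cyclisations, where the same copper enolates are trapped intramolecularly by C=O groups.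

Step 8
Reactants: 17 methyl (2R)-2-hydroxy-2-({3-(3-methylbut-2-en-1-yl)-4-[(triisopropylsilyl)oxy]phenyl}methyl)-3-oxo-3-{4-[(triisopropylsilyl)oxy]phenyl}propanoate
Product: 18 methyl (2R)-2-({3-{[(2R)-3,3-dimethyloxiran-2-yl]methyl}-4-[(triisopropylsilyl)oxy]phenyl}methyl)-2-hydroxy-3-oxo-3-{4-[(triisopropylsilyl)oxy]phenyl}propanoate
Conditions: Shi ketone (D-fructose-derived, 30 mol %), Oxone, K2CO3, n-Bu4NHSO4, MeCN/CH2(OMe)2/aq. Na2B4O7–EDTA buffer, 0 °C
Reagents that add atoms: potassium peroxymonosulfate (active component of Oxone), [K+].[O-]S(=O)(=O)OO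
Why: Shi asymmetric epoxidation; the chiral dioxirane attacks the trisubstituted prenyl alkene (the only C=C present) through the spiro transition state, which for the D-fructose-derived ketone gives the (R)-epoxide.

Step 9
Reactants: 18 methyl (2R)-2-({3-{[(2R)-3,3-dimethyloxiran-2-yl]methyl}-4-[(triisopropylsilyl)oxy]phenyl}methyl)-2-hydroxy-3-oxo-3-{4-[(triisopropylsilyl)oxy]phenyl}propanoate; 19 2-chloro-2-oxoethyl acetate (acetoxyacetyl chloride)
Product: 22 methyl (2R)-2-({3-{[(2R)-3,3-dimethyloxiran-2-yl]methyl}-4-[(triisopropylsilyl)oxy]phenyl}methyl)-4-hydroxy-5-oxo-3-{4-[(triisopropylsilyl)oxy]phenyl}-2,5-dihydrofuran-2-carboxylate, via lithium alkoxide 20 (not isolated), via acetoxyacetate ester 21 (not isolated)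
Conditions: LiHMDS (1.05 equiv), THF, −78 °C; 19, −78 → 0 °C; then DBU (2 equiv), MeCN, rt → 40 °C; pH 6 phosphate work-up
Reagents that add atoms: none
Why: O-acylation of the tertiary alkoxide, then DBU-mediated intramolecular aldol condensation of the acetoxyacetate onto the aryl ketone (5-exo); acetyl transfer and loss of acetate give the 3-hydroxybutenolide directly (the annulation used for 3-hydroxy-4-aryl-5,5-dialkylfuranones), and no bond to either stereocentre is broken.

Step 10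
Reactants: 22 methyl (2R)-2-({3-{[(2R)-3,3-dimethyloxiran-2-yl]methyl}-4-[(triisopropylsilyl)oxy]phenyl}methyl)-4-hydroxy-5-oxo-3-{4-[(triisopropylsilyl)oxy]phenyl}-2,5-dihydrofuran-2-carboxylate
Product: 23 methyl (2R)-2-({3-{[(2R)-3,3-dimethyloxiran-2-yl]methyl}-4-hydroxyphenyl}methyl)-4-hydroxy-3-(4-hydroxyphenyl)-5-oxo-2,5-dihydrofuran-2-carboxylate (CNP0331593.1)
Conditions: TBAF (2.5 equiv), AcOH (3 equiv), THF, 0 °C
Reagents that add atoms: none
Why: Fluoride cleavage of both aryl silyl ethers; acetic acid protonates each phenoxide at once, so the ortho phenoxide cannot open the neighbouring epoxide.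

## Compound list

1 | 4-bromophenol | Oc1ccc(Br)cc1 | starting material
2 | (4-bromophenoxy)triisopropylsilane | CC(C)[Si](Oc1ccc(Br)cc1)(C(C)C)C(C)C | intermediate
3 | carbon dioxide | O=C=O | starting material
4 | {4-[(triisopropylsilyl)oxy]phenyl}lithium | [Li]c1ccc(O[Si](C(C)C)(C(C)C)C(C)C)cc1 | intermediate
5 | lithium 4-[(triisopropylsilyl)oxy]benzoate | [Li+].[O-]C(=O)c1ccc(O[Si](C(C)C)(C(C)C)C(C)C)cc1 | intermediate
6 | 4-[(triisopropylsilyl)oxy]benzoic acid | OC(=O)c1ccc(O[Si](C(C)C)(C(C)C)C(C)C)cc1 | intermediate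
7 | methyl pyruvate (methyl 2-oxopropanoate) | CC(=O)C(=O)OC | starting material
8 | 4-[(triisopropylsilyl)oxy]benzoyl chloride | ClC(=O)c1ccc(O[Si](C(C)C)(C(C)C)C(C)C)cc1 | intermediate
9 | methyl 2-({4-[(triisopropylsilyl)oxy]benzoyl}oxy)prop-2-enoate | C=C(OC(=O)c1ccc(O[Si](C(C)C)(C(C)C)C(C)C)cc1)C(=O)OC | intermediate
10 | 4-iodophenol | Oc1ccc(I)cc1 | starting material
11 | 1-bromo-3-methylbut-2-ene (prenyl bromide) | CC(C)=CCBr | starting material
12 | sodium 4-iodophenolate | [Na+].[O-]c1ccc(I)cc1 | intermediate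
13 | 4-iodo-2-(3-methylbut-2-en-1-yl)phenol | CC(C)=CCc1cc(I)ccc1O | intermediate
14 | [4-iodo-2-(3-methylbut-2-en-1-yl)phenoxy]triisopropylsilane | CC(C)=CCc1cc(I)ccc1O[Si](C(C)C)(C(C)C)C(C)C | intermediate
15 | methyl (2Z)-3-{3-(3-methylbut-2-en-1-yl)-4-[(triisopropylsilyl)oxy]phenyl}-2-({4-[(triisopropylsilyl)oxy]benzoyl}oxy)prop-2-enoate | COC(=O)/C(OC(=O)c1ccc(O[Si](C(C)C)(C(C)C)C(C)C)cc1)=C/c1ccc(O[Si](C(C)C)(C(C)C)C(C)C)c(CC=C(C)C)c1 | intermediate
16 | methyl (2R)-2-{[diethoxy(methyl)silyl]oxy}-2-({3-(3-methylbut-2-en-1-yl)-4-[(triisopropylsilyl)oxy]phenyl}methyl)-3-oxo-3-{4-[(triisopropylsilyl)oxy]phenyl}propanoate | COC(=O)[C@](Cc1ccc(O[Si](C(C)C)(C(C)C)C(C)C)c(CC=C(C)C)c1)(O[Si](C)(OCC)OCC)C(=O)c1ccc(O[Si](C(C)C)(C(C)C)C(C)C)cc1 | intermediate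
17 | methyl (2R)-2-hydroxy-2-({3-(3-methylbut-2-en-1-yl)-4-[(triisopropylsilyl)oxy]phenyl}methyl)-3-oxo-3-{4-[(triisopropylsilyl)oxy]phenyl}propanoate | COC(=O)[C@](Cc1ccc(O[Si](C(C)C)(C(C)C)C(C)C)c(CC=C(C)C)c1)(O)C(=O)c1ccc(O[Si](C(C)C)(C(C)C)C(C)C)cc1 | intermediate
18 | methyl (2R)-2-({3-{[(2R)-3,3-dimethyloxiran-2-yl]methyl}-4-[(triisopropylsilyl)oxy]phenyl}methyl)-2-hydroxy-3-oxo-3-{4-[(triisopropylsilyl)oxy]phenyl}propanoate | COC(=O)[C@](Cc1ccc(O[Si](C(C)C)(C(C)C)C(C)C)c(C[C@H]2OC2(C)C)c1)(O)C(=O)c1ccc(O[Si](C(C)C)(C(C)C)C(C)C)cc1 | intermediate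
19 | 2-chloro-2-oxoethyl acetate (acetoxyacetyl chloride) | CC(=O)OCC(=O)Cl | starting material
20 | lithium alkoxide of 18 | COC(=O)[C@](Cc1ccc(O[Si](C(C)C)(C(C)C)C(C)C)c(C[C@H]2OC2(C)C)c1)(O[Li])C(=O)c1ccc(O[Si](C(C)C)(C(C)C)C(C)C)cc1 | intermediate
21 | methyl (2R)-2-{[(acetyloxy)acetyl]oxy}-2-({3-{[(2R)-3,3-dimethyloxiran-2-yl]methyl}-4-[(triisopropylsilyl)oxy]phenyl}methyl)-3-oxo-3-{4-[(triisopropylsilyl)oxy]phenyl}propanoate | COC(=O)[C@](Cc1ccc(O[Si](C(C)C)(C(C)C)C(C)C)c(C[C@H]2OC2(C)C)c1)(OC(=O)COC(C)=O)C(=O)c1ccc(O[Si](C(C)C)(C(C)C)C(C)C)cc1 | intermediate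
22 | methyl (2R)-2-({3-{[(2R)-3,3-dimethyloxiran-2-yl]methyl}-4-[(triisopropylsilyl)oxy]phenyl}methyl)-4-hydroxy-5-oxo-3-{4-[(triisopropylsilyl)oxy]phenyl}-2,5-dihydrofuran-2-carboxylate | COC(=O)[C@]1(Cc2ccc(O[Si](C(C)C)(C(C)C)C(C)C)c(C[C@H]3OC3(C)C)c2)OC(=O)C(O)=C1c1ccc(O[Si](C(C)C)(C(C)C)C(C)C)cc1 | intermediate
23 | methyl (2R)-2-({3-{[(2R)-3,3-dimethyloxiran-2-yl]methyl}-4-hydroxyphenyl}methyl)-4-hydroxy-3-(4-hydroxyphenyl)-5-oxo-2,5-dihydrofuran-2-carboxylate | COC(=O)[C@]1(Cc2ccc(O)c(C[C@H]3OC3(C)C)c2)OC(=O)C(O)=C1c1ccc(O)cc1 | target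

## Step count and weak points

Total: 10 steps. Longest linear sequence: 8 steps (1, 2, 3, 6, 7, 8, 9, 10).

**Step 7 (proposed new step).** The copper enolate may be silylated before the acyl shift (giving only the reduced ester), the hindered product ketone may be reduced, or the ee may be low. Fallback with known chemistry, from 15 back to 17: chemoselective homogeneous hydrogenation of the enol ester C=C ([Rh(cod)(dppb)]BF4, H2, CH2Cl2; the prenyl alkene is untouched) gives methyl 3-{3-(3-methylbut-2-en-1-yl)-4-[(triisopropylsilyl)oxy]phenyl}-2-({4-[(triisopropylsilyl)oxy]benzoyl}oxy)propanoate F1. The classical Chan rearrangement (LDA, THF, −78 → 0 °C) converts it into the racemic α-hydroxy-β-keto ester F2. Preparative chiral SFC isolates the (R)-enantiomer, which is 17.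

**Step 9.** The tertiary alkoxide is hindered, and the acetoxyacetate enolate could attack the methyl ester (Claisen) instead of the electron-rich aryl ketone. Fallback, from 18 to 23, with olefination before lactonisation: Horner–Wadsworth–Emmons reaction of the ketone of 18 with the lithium salt of methyl 2-(dimethoxyphosphoryl)-2-[(tert-butyldimethylsilyl)oxy]acetate (a reagent) gives dimethyl (2E,4R)-2-[(tert-butyldimethylsilyl)oxy]-4-({3-{[(2R)-3,3-dimethyloxiran-2-yl]methyl}-4-[(triisopropylsilyl)oxy]phenyl}methyl)-4-hydroxy-3-{4-[(triisopropylsilyl)oxy]phenyl}pent-2-enedioate F3. Its tertiary hydroxyl lactonises onto the cis ester on warming with catalytic DBU to give the 4-[(tert-butyldimethylsilyl)oxy] butenolide F4. TBAF/AcOH then removes all three silyl groups and gives 23.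

**Step 6.** The Heck coupling of the captodative 2-aroyloxy acrylate may be sluggish or lose the aroyl group. Fallback, from 14 back to 15, building the enol ester by O-acylation instead:
- Iodine–magnesium exchange (i-PrMgCl·LiCl, THF, −20 °C) gives chloro{3-(3-methylbut-2-en-1-yl)-4-[(triisopropylsilyl)oxy]phenyl}magnesium F5.
- CuI-catalysed opening of commercial methyl oxirane-2-carboxylate (seven non-hydrogen atoms) at C3 gives methyl 2-hydroxy-3-{3-(3-methylbut-2-en-1-yl)-4-[(triisopropylsilyl)oxy]phenyl}propanoate F6.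
- Dess–Martin oxidation gives methyl 3-{3-(3-methylbut-2-en-1-yl)-4-[(triisopropylsilyl)oxy]phenyl}-2-oxopropanoate F7, which exists largely as its Z-enol.
- O-acylation of F7 with acid chloride 8 (made from 6 as in step 3; Et3N, DMAP, CH2Cl2) gives 15.

## Further compounds

F1 | step 7 | methyl 3-{3-(3-methylbut-2-en-1-yl)-4-[(triisopropylsilyl)oxy]phenyl}-2-({4-[(triisopropylsilyl)oxy]benzoyl}oxy)propanoate (stereocentre not controlled) | COC(=O)C(Cc1ccc(O[Si](C(C)C)(C(C)C)C(C)C)c(CC=C(C)C)c1)OC(=O)c1ccc(O[Si](C(C)C)(C(C)C)C(C)C)cc1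
F2 | step 7 | racemic methyl 2-hydroxy-2-({3-(3-methylbut-2-en-1-yl)-4-[(triisopropylsilyl)oxy]phenyl}methyl)-3-oxo-3-{4-[(triisopropylsilyl)oxy]phenyl}propanoate | COC(=O)C(Cc1ccc(O[Si](C(C)C)(C(C)C)C(C)C)c(CC=C(C)C)c1)(O)C(=O)c1ccc(O[Si](C(C)C)(C(C)C)C(C)C)cc1
F3 | step 9 | dimethyl (2E,4R)-2-[(tert-butyldimethylsilyl)oxy]-4-({3-{[(2R)-3,3-dimethyloxiran-2-yl]methyl}-4-[(triisopropylsilyl)oxy]phenyl}methyl)-4-hydroxy-3-{4-[(triisopropylsilyl)oxy]phenyl}pent-2-enedioate | COC(=O)[C@](Cc1ccc(O[Si](C(C)C)(C(C)C)C(C)C)c(C[C@H]2OC2(C)C)c1)(O)/C(c1ccc(O[Si](C(C)C)(C(C)C)C(C)C)cc1)=C(/O[Si](C)(C)C(C)(C)C)C(=O)OC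
F4 | step 9 | methyl (2R)-4-[(tert-butyldimethylsilyl)oxy]-2-({3-{[(2R)-3,3-dimethyloxiran-2-yl]methyl}-4-[(triisopropylsilyl)oxy]phenyl}methyl)-5-oxo-3-{4-[(triisopropylsilyl)oxy]phenyl}-2,5-dihydrofuran-2-carboxylate | COC(=O)[C@]1(Cc2ccc(O[Si](C(C)C)(C(C)C)C(C)C)c(C[C@H]3OC3(C)C)c2)OC(=O)C(O[Si](C)(C)C(C)(C)C)=C1c1ccc(O[Si](C(C)C)(C(C)C)C(C)C)cc1
F5 | step 6 | chloro{3-(3-methylbut-2-en-1-yl)-4-[(triisopropylsilyl)oxy]phenyl}magnesium | Cl[Mg]c1ccc(O[Si](C(C)C)(C(C)C)C(C)C)c(CC=C(C)C)c1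
F6 | step 6 | methyl 2-hydroxy-3-{3-(3-methylbut-2-en-1-yl)-4-[(triisopropylsilyl)oxy]phenyl}propanoate (racemic) | COC(=O)C(O)Cc1ccc(O[Si](C(C)C)(C(C)C)C(C)C)c(CC=C(C)C)c1
F7 | step 6 | methyl 3-{3-(3-methylbut-2-en-1-yl)-4-[(triisopropylsilyl)oxy]phenyl}-2-oxopropanoate | COC(=O)C(=O)Cc1ccc(O[Si](C(C)C)(C(C)C)C(C)C)c(CC=C(C)C)c1
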